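1.43 was the number I began with: the highest G reading of the midnight run, 20% at 2.08 d, over the highest of the spring run, 14% at 2.00 d, for 2.00 times the Q.

common to all: L 1.5 M (fed, over 25 h)

| charge | Q | remark | time |
|---|---|---|---|
| midnight | 1.8 M | the very flask that is asked about, followed so far; the fed solution adds 0.10 times the starting volume |  |
| spring | 0.90 M | run made earlier; the fed solution adds 0.10 times the starting volume |  |
| flask | 1.80 M | the fed solution adds 0.10 times the starting volume | 6.0 d |

- midnight (time / d: G / %): 0.500: 7; 0.625: 5; 1.04: 14; 1.25: 17; 2.08: 20; 3.00: 16
- spring (time / d: G / %): 0.500: 3; 0.833: 7; 1.25: 12; 2.00: 14; 4.00: 12; 6.00: 0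

(scatter of a reading: 1.5 percentage points)

- when, up to 6.0 d, the flask holds most G
- the amount of G, in percent of the L charged, at that time
- earliest time at which at least nineteen twentieths of that best amount are there, in d
- latest time at which they still are, in d

- charges are per starting volume, the dose included; the dosed solution carries all of it
- the numbers in the tables scatter with a standard deviation of 1.5 percentage points
- percentages count the whole charge, also what has not yet gone in

How does the G peak follow the Q charge? The peak ratio stood below the charge ratio, so I took n, the apparent order in Q: the power of the Q charge that the G peak follows, the logarithm of the peak ratio over the logarithm of the charge ratio. From these readings 0.515, about half, and it carries their scatter of 1.5 percentage points.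

Does Q move the time of the peak? The times of the two highest readings stood in a ratio of 1.04, so I looked for the top of the midnight run between its flanking readings at 1.25 d and 3.00 d.

How wide is the top? The flask asked about is the midnight run followed further. The level asked for lay 1 point under its top reading, but its flanking readings lay 3 points and 4 points under it, so, within their scatter, I expected the window between 1.25 d and 3.00 d.

The forecast I wrote down put 20% (range 18.5% to 22%) at 1.85 d (1.55 d to 2.2 d), opening at 1.5 d (1.25 d to 1.75 d) and shutting at 2.4 d (2.1 d to 2.75 d), on the view that “The rise is steeper than the fall”.

The flask gave 19.1% at 1.87 d, and held the level from 1.44 d to 2.44 d, a window of 24.0 h for stopping it.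

    L ⇌ D (K = 0.470, k = 9.20 × 10⁻⁵ /s)
    Q → J (k = 3.00 × 10⁻⁵ /s)
    D + J → G (k = 4.60 × 10⁻⁵ /M/s)
    2 J → X (k = 4.80 × 10⁻⁵ /M/s)
    G → Z (k = 3.60 × 10⁻⁶ /s)

At the best time in the flask, Q, the limiting reagent, stood at 0.793% of its own charge. From the flask's 19.1% with n of 0.515, I reckoned 11.9% for a neighbour flask charged with 0.72 M of Q, and that neighbour flask reached 12.6%.

The runs were computed with constants of no real substance.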